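1. I wanted to know what stands in this flask at 2.5 min, and whether the neighbour charged with more starting material ends with more.

- north-east: starting material 0.0010 M (in portions, 2); partner 1 equiv; the very flask that is asked about, followed so far; portions every 1.5 s
- flask: starting material 0.0010 M (in portions, 2); partner 1.00 equiv; time 2.5 min; the portions of starting material follow each other after 1.5 s, the first at the start

north-east run (percent of the starting material charged)

| time / s | starting material / % | over-reaction product / % |
|---|---|---|
| 10.0 | 41.7 | 5.7 |
| 12.0 | 35.9 | 7.8 |
| 25.0 | 20.3 | 32.2 |
| 50.0 | 10.8 | 64.4 |

(scatter of a reading: 1 percentage point)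

* concentration of starting material at 2.5 min, in M
* concentration of over-reaction product at 2.5 min, in M
* concentration of partner at 2.5 min, in M

2. Partner was charged equal to starting material. Taking them as used one for one, the two stay equal once both portions are in, so the rate goes with the square of one concentration. That rate integrates in closed form: the reciprocal concentration equals the reciprocal of the charge plus k times the time.

3. From the first and last readings, k came to 172 L mol⁻¹ s⁻¹. I called this apparent second-order rate constant the meeting constant. The earlier stretch gave 169 L mol⁻¹ s⁻¹ and the later one 173 L mol⁻¹ s⁻¹, so the line looked straight. It remains a reading, though, since the last point is 10.8% with a scatter of 1 percentage point.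

4. I set the portions aside, their interval of 1.5 s being much shorter than 2.5 min. In this flask the charge term came to 3.89% of the time term. The reciprocal in this flask is therefore nearly k times the time, and its charge matters little because the time term is much larger. I reckoned 3.74 × 10⁻⁵ M of starting material for this flask and 3.80 × 10⁻⁵ M for the neighbour charged with 0.0017 M at the same equivalents and the same time, and partner the same as starting material in each. For the over-reaction product I made no reckoning. The unread gap in this flask shrank from 47.5% at 25.0 s to 24.8% at 50.0 s, so I expected the over-reaction product near the charge.

5. The forecast gave 3.800 × 10⁻⁵ M of starting material, a little above my figure, with 3.800 × 10⁻⁵ M of partner and 9.300 × 10⁻⁴ M of over-reaction product: “That is linear, with a slope of about 0.0017 per % per s, so this is clean second-order behaviour.”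

6. The flask gave 4.21 × 10⁻⁵ M of starting material, 4.21 × 10⁻⁵ M of partner and 9.40 × 10⁻⁴ M of over-reaction product.

    starting material + partner → intermediate A (k = 147 L mol⁻¹ s⁻¹)
    starting material + partner → intermediate B (k = 5.31 L mol⁻¹ s⁻¹)
    intermediate B → target (k = 0.0802 s⁻¹)
    intermediate A ⇌ target (K = 1.10, k = 0.0521 s⁻¹)
    target → over-reaction product (k = 0.171 s⁻¹)

7. The neighbour, for which I had reckoned 3.80 × 10⁻⁵ M of starting material, stood at 4.29 × 10⁻⁵ M after 2.5 min, beside 4.21 × 10⁻⁵ M in this flask. In this flask at 2.50 min, the remaining starting material had a half-life of 2.31 min by the meeting constant, much longer than the 0.068 min of target on its path to over-reaction product. Target stood there at 0.378% of the charge, against 94.0% of over-reaction product.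

The data stem from a simulated flask for an exercise, and the scatter is random.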